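**Plan**

- Retrosynthesis: the CH2OH on C1 of the catechol ring (ring A) is taken back to the aldehyde. One C–C cut follows, between C2 of ring A and the benzylic carbon C7' of the 3-bromo-4-hydroxybenzyl unit (ring B). The C3 hydroxyl of ring A is then traced to the methyl ether of 5-bromovanillin.
- Enabling feature: in ring B the C4' hydroxyl is para to C7', so ring B can be unmasked as a para-quinone methide (C7'=C1', C4'=O). In ring A the C3 hydroxyl is ortho to C2–H, so its oxide makes C2 the carbon end of an ambident phenoxide. The C4 oxide/C1 formyl pair (a vinylogous carboxylate) stays conjugated only if attack comes at C2.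
- Forward order: no ring is made and both benzene rings are bought with bromine in place. The sequence is demethylation (step 1), union of the rings at C2–C7' (step 2) and reduction of the aldehyde (step 3).
- Helper: the aldehyde oxidation level at C1 keeps ring A's own para-hydroxybenzylic carbon from ionising during the union. It is taken to the alcohol last, without acid.
- Stereochemistry (remark): the target has no stereocentre, axis or double-bond isomerism, so there is no enantiomer to select. The one sp3 ring carbon that arises in step 2 is lost on rearomatisation.

Key step: step 2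

**Route**

Step 1
Reactants: 1 5-bromovanillin (3-bromo-4-hydroxy-5-methoxybenzaldehyde)
Product: 2 3-bromo-4,5-dihydroxybenzaldehyde
Conditions: AlCl3 (1.2 equiv), pyridine (4.5 equiv), CH2Cl2, reflux, Ar; then 2 M HCl, 0 °C to rt
Reagents that add atoms: none
Why: Chelation-assisted aryl methyl ether cleavage (AlCl3–pyridine demethylation): aluminium binds the ortho-hydroxy/methoxy pair and pyridine removes the activated O-methyl group by SN2, so only this ether is cleaved while the aldehyde and the aryl bromide should stay untouched.

Step 2
Reactants: 2 3-bromo-4,5-dihydroxybenzaldehyde (3 equiv); 3 3-bromo-4-hydroxybenzyl alcohol (1 equiv)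
Product: 6 5-bromo-2-[(3-bromo-4-hydroxyphenyl)methyl]-3,4-dihydroxybenzaldehyde, via para-quinone methide 4 (not isolated), via cyclohexa-2,4-dienone adduct 5 (not isolated)
Conditions: aq NaOH (2 equiv per 2, 1 equiv per 3; pH about 12), degassed H2O, Ar, 95 °C, 3 added over 8 h, then 12 h; then 1 M HCl to pH 3, 0 °C
Reagents that add atoms: none
Why: Mechanism (ring A locants as in 6: CHO on C1, reacting carbon C2, oxides on C3 and C4, Br on C5, H on C6): the phenoxide of 3 expels hydroxide from its para-benzylic carbon by 1,6-elimination to give para-quinone methide 4, the catecholate dianion of 2 adds to the exocyclic CH2 of 4 through C2 (a 1,6-conjugate addition that rearomatises ring B and dearomatises ring A to dienone 5), and proton loss from C2 rearomatises ring A and makes the C–C bond formation irreversible, water being the only co-product. The closest known reaction type is the base-promoted condensation of phenolates with hydroxymethylphenols through quinone methides (resole-type diarylmethane formation, a Friedel–Crafts-type 1,6-addition). No ring is closed and no stereocentre is set, since the only sp3 ring carbon (C2 in 5) is lost on tautomerisation. The step needs alkylation at carbon and not at oxygen, at C2 and not at C6, and cross-condensation ahead of self-condensation; alkylation at oxygen is reversible under the conditions (an aryl 4-hydroxybenzyl ether re-ionises to 4) whereas alkylation at carbon is not, so material should drain to carbon. Attack at C2 leaves the C4-oxide/C1-formyl vinylogous carboxylate conjugated in 5, whereas attack at C6 would interrupt it and C6 is flanked by Br and CHO; this is the same carbon at which 3-hydroxy-4-alkoxybenzaldehydes are halogenated. The dianion of 2 is a far stronger carbon nucleophile than the 2-bromophenoxide of 3 and is kept in excess by the slow addition of 3, while the aldehyde at C1 keeps ring A from forming a quinone methide of its own.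

Step 3
Reactants: 6 5-bromo-2-[(3-bromo-4-hydroxyphenyl)methyl]-3,4-dihydroxybenzaldehyde
Product: 7 [5-bromo-2-[(3-bromo-4-hydroxyphenyl)methyl]-3,4-dihydroxyphenyl]methanol (the target; achiral)
Conditions: NaBH4 (2 equiv), THF–H2O (4:1), Ar, 0 °C to rt; then aq NH4Cl to pH 6–7, 0 °C; EtOAc extraction, no acid and no alcohol solvent in the isolation
Reagents that add atoms: none
Why: Borohydride reduction of an aryl aldehyde, as in the reduction of hydroxybenzaldehydes to hydroxybenzyl alcohols in aqueous base; aryl bromides and phenols are inert to NaBH4, and the low temperature with near-neutral work-up should keep the new 4-hydroxybenzylic alcohol from ionising.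

**Compound list**

1 | 5-bromovanillin (3-bromo-4-hydroxy-5-methoxybenzaldehyde), purchased | COc1cc(C=O)cc(Br)c1O | starting material
2 | 3-bromo-4,5-dihydroxybenzaldehyde | O=Cc1cc(O)c(O)c(Br)c1 | intermediate
3 | 3-bromo-4-hydroxybenzyl alcohol [2-bromo-4-(hydroxymethyl)phenol], purchased | OCc1ccc(O)c(Br)c1 | starting material
4 | 2-bromo-4-methylidenecyclohexa-2,5-dien-1-one (para-quinone methide, not isolated) | C=C1C=CC(=O)C(Br)=C1 | intermediate
5 | 3-bromo-6-[(3-bromo-4-hydroxyphenyl)methyl]-4-hydroxy-5-oxocyclohexa-1,3-diene-1-carbaldehyde (racemic at C6, present as its anion, not isolated) | O=CC1=CC(Br)=C(O)C(=O)C1Cc1ccc(O)c(Br)c1 | intermediate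
6 | 5-bromo-2-[(3-bromo-4-hydroxyphenyl)methyl]-3,4-dihydroxybenzaldehyde | O=Cc1cc(Br)c(O)c(O)c1Cc1ccc(O)c(Br)c1 | intermediate
7 | [5-bromo-2-[(3-bromo-4-hydroxyphenyl)methyl]-3,4-dihydroxyphenyl]methanol, also 6-bromo-3-[(3-bromo-4-hydroxyphenyl)methyl]-4-(hydroxymethyl)benzene-1,2-diol (achiral) | OCc1cc(Br)c(O)c(O)c1Cc1ccc(O)c(Br)c1 | target

**Totals and risks**

Total step count: 3. Longest linear sequence: 3 steps (1 → 2 → 6 → 7); 3 enters as a purchased fragment in step 2.

Steps most likely to fail, in order of risk:

1. Step 2. What may go wrong: loss of site control when the quinone methide is captured (attack at the ring carbon between formyl and bromine, or at oxygen without return), self-condensation of the hydroxybenzyl partner, and air oxidation of the catecholate in hot base. The fallback sets out from 2 and comes back at 6; it replaces the C–H benzylation by a cross-coupling at a halogen placed beforehand. The more acidic hydroxyl of 2 (para to the formyl group) would be methylated selectively (MeI 1 equiv, Li2CO3, DMF) to give 3-bromo-5-hydroxy-4-methoxybenzaldehyde F1. Iodination ortho to the remaining phenol (ICl, pyridine, dioxane) should give 5-bromo-3-hydroxy-2-iodo-4-methoxybenzaldehyde F2, and a second methylation (MeI, K2CO3, DMF) 5-bromo-2-iodo-3,4-dimethoxybenzaldehyde F3. Purchased 3-bromo-4-methoxybenzyl alcohol would be converted with PBr3 into 3-bromo-4-methoxybenzyl bromide F4, and this with zinc dust and LiCl in THF into (3-bromo-4-methoxybenzyl)zinc bromide F5. A Negishi coupling of F3 with F5 (Pd(PPh3)4, THF, rt to 40 °C), in which the C–I bond should react well ahead of both C–Br bonds, should give 5-bromo-2-[(3-bromo-4-methoxyphenyl)methyl]-3,4-dimethoxybenzaldehyde F6. BBr3 (CH2Cl2, −78 °C to rt) should then cleave the three methyl ethers and return 6.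

2. Step 3. What may go wrong: over-reduction of the new benzylic alcohol to a methyl group and self-alkylation, both through the quinone methide that the C4 phenoxide of ring A can form once C1 carries CH2OH; further loss of the product on acidic work-up or on silica. The fallback sets out from 6 and comes back at 7; it masks the phenols before the hydride step. Ac2O in pyridine should give 5-bromo-2-[(4-acetoxy-3-bromophenyl)methyl]-3,4-diacetoxybenzaldehyde F7. BH3·THF (THF, 0 °C) should reduce only the aldehyde, giving the tri-O-acetyl derivative of 7 with free CH2OH, F8. K2CO3 in degassed MeOH at 0 °C, followed by NH4Cl buffer, should remove the three acetates in the absence of hydride and give 7.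

3. Step 1. What may go wrong: incomplete ether cleavage, and loss or air oxidation of the catechol while the aluminium chelate is hydrolysed. The fallback sets out from 1 and comes back at 2; it replaces the Lewis-acid cleavage by SN2 dealkylation at the methyl carbon with a soft nucleophile under basic conditions. Sodium ethanethiolate (EtSH, NaH, 4 equiv) in DMF at 120 °C under argon, then acidification, should give 2 directly; no compound outside the list is made (F0).

**Further compounds**

F0 | step 1 | none | none
F1 | step 2 | 3-bromo-5-hydroxy-4-methoxybenzaldehyde | COc1c(O)cc(C=O)cc1Br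
F2 | step 2 | 5-bromo-3-hydroxy-2-iodo-4-methoxybenzaldehyde | COc1c(Br)cc(C=O)c(I)c1O
F3 | step 2 | 5-bromo-2-iodo-3,4-dimethoxybenzaldehyde | COc1c(Br)cc(C=O)c(I)c1OC
F4 | step 2 | 3-bromo-4-methoxybenzyl bromide | COc1ccc(CBr)cc1Br
F5 | step 2 | (3-bromo-4-methoxybenzyl)zinc bromide | COc1ccc(C[Zn]Br)cc1Br
F6 | step 2 | 5-bromo-2-[(3-bromo-4-methoxyphenyl)methyl]-3,4-dimethoxybenzaldehyde | COc1ccc(Cc2c(C=O)cc(Br)c(OC)c2OC)cc1Br
F7 | step 3 | 5-bromo-2-[(4-acetoxy-3-bromophenyl)methyl]-3,4-diacetoxybenzaldehyde | CC(=O)Oc1ccc(Cc2c(C=O)cc(Br)c(OC(C)=O)c2OC(C)=O)cc1Br
F8 | step 3 | 2-bromo-4-[[4-bromo-2,3-diacetoxy-6-(hydroxymethyl)phenyl]methyl]phenyl acetate | CC(=O)Oc1ccc(Cc2c(CO)cc(Br)c(OC(C)=O)c2OC(C)=O)cc1Br
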